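**Retrosynthetic overview**
- Rings A and B are bought intact. Ring A is acetophenone 1, which brings O1, 7-OMe and 8-OMe. Ring B is isovanillin 2, which brings 3'-OH and 4'-OMe.
- Ring C is the only ring made: first the aldol C–C bond, then the O1–C2 bond. 1 + 2 pass through chalcone 3 and flavanone 4 to flavone 5.
- C5–O disconnection: the C4 ketone directs C–H oxygenation of 5, through trifluoroacetates 6 and 7, to 5-hydroxyflavone 8.
- C6–O disconnection (last bond, key step): chelate-directed oxygen-atom transfer to the only remaining ring-A C–H of 8, through dienone 9, gives target 10.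
- There is no separate protecting-group step, and no isolated compound has a stereocentre.

Assumption: the target has no stereocentre or stereogenic axis, so there is no enantiomer to select and the route delivers the one achiral structure given; 1 and 2 are taken as catalogue chemicals.

**Step 1**
Reactants: 1 2'-hydroxy-3',4'-dimethoxyacetophenone; 2 isovanillin (3-hydroxy-4-methoxybenzaldehyde)
Product: 5 3'-hydroxy-7,8,4'-trimethoxyflavone, via chalcone 3 (not isolated), via flavanone 4 (not isolated)
Conditions: pyrrolidine (0.5 equiv), I2 (10 mol %), DMSO, 140 °C, 8 h; pour into water, filter, recrystallise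
Reagents that add atoms: none
Why: Amine-catalysed Claisen–Schmidt (aldol) condensation gives 3, the 2'-OH closes ring C by oxa-Michael addition (O1–C2 bond) to 4, and the iodine/DMSO couple dehydrogenates C2–C3 and so erases the transient C2 stereocentre; the phenol of 2 sits meta to the aldehyde and does not deactivate it.

**Step 2**
Reactants: 5 3'-hydroxy-7,8,4'-trimethoxyflavone
Product: 8 5,3'-dihydroxy-7,8,4'-trimethoxyflavone, via 3'-trifluoroacetate 6 (not isolated), via 5,3'-bis(trifluoroacetate) 7 (not isolated)
Conditions: [RuCl2(p-cymene)]2 (5 mol %), PhI(OCOCF3)2 (1.5 equiv), CF3CO2H/(CF3CO)2O 3:1, 80 °C, 6 h; concentrate; THF/H2O, rt, 1 h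
Reagents that add atoms: [bis(trifluoroacetoxy)iodo]benzene, O=C(OI(OC(=O)C(F)(F)F)c1ccccc1)C(F)(F)F (delivers the 5-OCOCF3 group of 7, of which O-5 stays in 8); trifluoroacetic anhydride, O=C(OC(=O)C(F)(F)F)C(F)(F)F (delivers the 3'-O-trifluoroacetyl group of 6 and 7, none of which stays in 8)
Why: This is a ketone-directed ruthenium-catalysed ortho C–H oxygenation, known for flavones: the C4 carbonyl holds divalent ruthenium in a five-membered metallacycle at C5 (the only peri C–H), the trivalent-iodine oxidant triggers C–O bond formation to the trifluoroacetate, the anhydride keeps both phenols as electron-poor esters so that neither ring is over-oxidised (no 5,8-quinone), and water cleaves both labile esters.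

**Step 3**
Reactants: 8 5,3'-dihydroxy-7,8,4'-trimethoxyflavone
Product: 10 5,6,3'-trihydroxy-7,8,4'-trimethoxyflavone, via 6-hydroxydienone 9 (not isolated)
Conditions: Sc(OTf)3 (20 mol %), 2,6-lutidine (20 mol %), (±)-trans-2-(phenylsulfonyl)-3-phenyloxaziridine (1.1 equiv), 4 Å MS, CH2Cl2/MeCN 4:1, 0 °C → rt, Ar, 12 h; wash with aq. citric acid/ascorbic acid under Ar
Reagents that add atoms: 2-(phenylsulfonyl)-3-phenyloxaziridine (Davis reagent, racemic), O=S(=O)(c1ccccc1)N1OC1c1ccccc1
Why: Proposed new method: chelate-directed ortho C–H hydroxylation of a phenol by oxygen-atom transfer from an N-sulfonyloxaziridine, not yet shown for any phenol-to-catechol conversion or any flavone; trivalent scandium binds the 4-keto/5-hydroxy pocket (the same acid-stable site that aluminium shift reagents pick out in flavonoids), the weak base removes only this metal-acidified proton so that the 3'-OH stays a neutral, poorly nucleophilic phenol, the resulting phenolate pushes electron density onto C6 (ortho to O5, ortho to 7-OMe, para to O1, the only C–H of ring A and the usual site of electrophilic substitution), the oxaziridine held on the same metal through a sulfonyl oxygen presents its electrophilic O to C6 and not to the remote C8, C6 attacks O with N–O cleavage and loss of the sulfonimine to give dienone 9, and 9 re-aromatises by tautomerisation to the catechol, so its C6 stereocentre vanishes; because this is a closed-shell two-electron transfer from about one equivalent of a mild oxidant, the single-electron path that would turn the 5-hydroxy-8-methoxy pair into a 5,8-quinone is avoided; the closest known reaction types are the Davis α-hydroxylation of metal enolates and β-dicarbonyl chelates and the Sc(OTf)3-catalysed hydroxylative dearomatisation of 2-naphthols by oxaziridines.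

**Compound list**
1 | 2'-hydroxy-3',4'-dimethoxyacetophenone | CC(=O)c1ccc(OC)c(OC)c1O | starting material
2 | isovanillin (3-hydroxy-4-methoxybenzaldehyde) | COc1ccc(C=O)cc1O | starting material
3 | (E)-1-(2-hydroxy-3,4-dimethoxyphenyl)-3-(3-hydroxy-4-methoxyphenyl)prop-2-en-1-one (chalcone) | COc1ccc(/C=C/C(=O)c2ccc(OC)c(OC)c2O)cc1O | intermediate
4 | (±)-3'-hydroxy-7,8,4'-trimethoxyflavanone (racemic at C2) | COc1ccc(C2CC(=O)c3ccc(OC)c(OC)c3O2)cc1O | intermediate
5 | 3'-hydroxy-7,8,4'-trimethoxyflavone | COc1ccc(-c2cc(=O)c3ccc(OC)c(OC)c3o2)cc1O | intermediate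
6 | 3'-(trifluoroacetoxy)-7,8,4'-trimethoxyflavone | COc1ccc(-c2cc(=O)c3ccc(OC)c(OC)c3o2)cc1OC(=O)C(F)(F)F | intermediate
7 | 5,3'-bis(trifluoroacetoxy)-7,8,4'-trimethoxyflavone | COc1ccc(-c2cc(=O)c3c(OC(=O)C(F)(F)F)cc(OC)c(OC)c3o2)cc1OC(=O)C(F)(F)F | intermediate
8 | 5,3'-dihydroxy-7,8,4'-trimethoxyflavone | COc1ccc(-c2cc(=O)c3c(O)cc(OC)c(OC)c3o2)cc1O | intermediate
9 | (±)-6-hydroxy-2-(3-hydroxy-4-methoxyphenyl)-7,8-dimethoxy-6H-chromene-4,5-dione (keto tautomer of 10, racemic at C6) | COc1ccc(cc1O)C1=CC(=O)C2=C(O1)C(OC)=C(OC)C(O)C2=O | intermediate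
10 | 5,6,3'-trihydroxy-7,8,4'-trimethoxyflavone (achiral) | COc1ccc(-c2cc(=O)c3c(O)c(O)c(OC)c(OC)c3o2)cc1O | target

**Total step count:** 3. **Longest linear sequence:** 3 (both starting materials enter in step 1).

**Steps most likely to fail (ranked)**

Step 3, the new C6–H hydroxylation, is the most likely to fail, and there are four ways it could do so. The scandium-bound phenolate may be too weak a carbon nucleophile for the oxaziridine. The catechol product may hold the catalyst. The sulfonimine by-product may capture C6 in an aza-Friedel–Crafts reaction. The catechol may go on to the 5,6-quinone. The fallback uses known chemistry, sets out from 8 and comes back at 10. It is the classical two-stage ortho-oxidation of flavonoid phenols, in which a C–C bond is made first and then exchanged for C–O. Duff formylation of 8 (hexamethylenetetramine, CF3CO2H, 80 °C, then aq. HCl) places the aldehyde on the only free ring-A carbon and gives 6-formyl-5,3'-dihydroxy-7,8,4'-trimethoxyflavone F1. Dakin oxidation (30 % H2O2, aq. NaOH, pyridine, 0 °C, N2) moves the aryl group from carbon to oxygen and gives 6-formyloxy-5,3'-dihydroxy-7,8,4'-trimethoxyflavone F2. F2 is saponified in the same flask to 10.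

Step 2 may fail in two ways. The trivalent-iodine oxidant may attack the electron-rich rings faster than the metallacycle turns over. Alternatively, any 5-phenol set free early may be oxidised to the 5,8-quinone. The fallback sets out from 2 and comes back at 8, bringing O-5 in with ring A instead of by C–H activation. Catalogue 2'-hydroxy-3',4',6'-trimethoxyacetophenone F3 is condensed with 2 (KOH, EtOH, rt) to (E)-1-(2-hydroxy-3,4,6-trimethoxyphenyl)-3-(3-hydroxy-4-methoxyphenyl)prop-2-en-1-one F4. I2 (cat.) in DMSO at 130 °C closes and dehydrogenates F4 to 3'-hydroxy-5,7,8,4'-tetramethoxyflavone F5. BCl3 (CH2Cl2, −78 → 0 °C) then cleaves only the 5-OMe, which lies peri to the carbonyl and is held in a boron chelate, and gives 8.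

Step 1 may stall at the flavanone, the hot amine may open the pyrone ring, or the free phenol may lower the yield. The fallback sets out from 1 and comes back at 5. It is the Baker–Venkataraman route, in which the C–C bond comes from an acyl shift and ring C closes by cyclodehydration. 1 is esterified with catalogue 3-(benzyloxy)-4-methoxybenzoic acid F6 (EDC·HCl, DMAP, CH2Cl2) to 6-acetyl-2,3-dimethoxyphenyl 3-(benzyloxy)-4-methoxybenzoate F7. KOH in pyridine at 50 °C shifts the aroyl group to carbon and gives 1-[3-(benzyloxy)-4-methoxyphenyl]-3-(2-hydroxy-3,4-dimethoxyphenyl)propane-1,3-dione F8. p-TsOH (cat.) in refluxing toluene cyclodehydrates F8 to 3'-(benzyloxy)-7,8,4'-trimethoxyflavone F9. Hydrogenolysis (H2, Pd/C, EtOAc/MeOH, rt) gives 5.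

**Further compounds**
F1 | step 3 | 6-formyl-5,3'-dihydroxy-7,8,4'-trimethoxyflavone | COc1ccc(-c2cc(=O)c3c(O)c(C=O)c(OC)c(OC)c3o2)cc1O
F2 | step 3 | 6-formyloxy-5,3'-dihydroxy-7,8,4'-trimethoxyflavone | COc1ccc(-c2cc(=O)c3c(O)c(OC=O)c(OC)c(OC)c3o2)cc1O
F3 | step 2 | 2'-hydroxy-3',4',6'-trimethoxyacetophenone | CC(=O)c1c(OC)cc(OC)c(OC)c1O
F4 | step 2 | (E)-1-(2-hydroxy-3,4,6-trimethoxyphenyl)-3-(3-hydroxy-4-methoxyphenyl)prop-2-en-1-one | COc1ccc(/C=C/C(=O)c2c(OC)cc(OC)c(OC)c2O)cc1O
F5 | step 2 | 3'-hydroxy-5,7,8,4'-tetramethoxyflavone | COc1ccc(-c2cc(=O)c3c(OC)cc(OC)c(OC)c3o2)cc1O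
F6 | step 1 | 3-(benzyloxy)-4-methoxybenzoic acid | COc1ccc(C(=O)O)cc1OCc1ccccc1
F7 | step 1 | 6-acetyl-2,3-dimethoxyphenyl 3-(benzyloxy)-4-methoxybenzoate | CC(=O)c1ccc(OC)c(OC)c1OC(=O)c1ccc(OC)c(OCc2ccccc2)c1
F8 | step 1 | 1-[3-(benzyloxy)-4-methoxyphenyl]-3-(2-hydroxy-3,4-dimethoxyphenyl)propane-1,3-dione | COc1ccc(C(=O)CC(=O)c2ccc(OC)c(OC)c2O)cc1OCc1ccccc1
F9 | step 1 | 3'-(benzyloxy)-7,8,4'-trimethoxyflavone | COc1ccc(-c2cc(=O)c3ccc(OC)c(OC)c3o2)cc1OCc1ccccc1
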